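The numbers in the tables were computed from invented constants, noise included.

At 10 min I wanted the target in a flask nobody had run, and I had these three runs.

in all of them: free catalyst 3 mol%
- Thursday's: solid substrate 7 mM; second substrate 0.50 equiv; run made earlier
- Saturday's: solid substrate 11 mM; second substrate 0.50 equiv; run made earlier
- Wednesday's: solid substrate 5 mM; second substrate 0.75 equiv; run made earlier
- flask: solid substrate 5.0 mM; second substrate 0.500 equiv; time 10 min

- Thursday's (time / min: target / %): 2.00: 16.9; 4.00: 45.6; 6.00: 76.1; 8.00: 92.0; 10.0: 97.6
- Saturday's (time / min: target / %): 2.00: 15.0; 4.00: 38.4; 6.00: 62.2; 8.00: 85.6; 10.0: 96.5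
- Wednesday's (time / min: target / %): 0.833: 3.1; 1.50: 9.5; 3.00: 32.6; 5.00: 65.7; 10.0: 95.8

(each reading ± 0.5 percentage points)

- as a solid, counted per litre of solution: solid substrate
- steps that have been proposed: solid substrate <-> starting material; starting material + free catalyst <-> catalyst intermediate A; catalyst intermediate B -> free catalyst + second product; second substrate + free catalyst <-> catalyst intermediate B; catalyst intermediate A -> free catalyst + target
- at the start none of the solid substrate is in solution

- midnight: doubling the amount of free catalyst, all else as stated
- winter: doubling the dissolution coefficient of the solid substrate, all else as stated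
- noon: doubling the solubility of the solid substrate, all else as stated

* how much target there is at 10 min, in percent of the solid substrate charged
* the change that raises the amount of target at 10 min, in percent of the solid substrate charged most ("none" if none brings more than 2 percentage points) (midnight / winter / noon / none)
* amount of target at 10 min, in percent of the solid substrate charged, after noon

- Late in Thursday's run, the part of the charge not yet target fell from 8.00% to 2.40% in 2.00 min, a pseudo-first-order tail of 0.602 min⁻¹. Thursday's charged c(free catalyst) was 0.210 mM, so each mM of that charge gave 2.87 mM⁻¹ min⁻¹, as a reading.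
- The flask's charge is 0.150 mM, from which I reckoned a tail of 0.430 min⁻¹.
- For the early end I borrowed Wednesday's run, which had the same c(free catalyst) but more second substrate. It had 34.3% not yet target at 5.00 min.
- Joining the two ends gave 96.0%.
- The weak link was Thursday's last remainder, 2.40% from one reading with a scatter of 0.5 percentage points. So I reckoned again from 6.00 min to 10.0 min the tail constant per catalyst, the first-order constant of the part not yet target divided by the charged c(free catalyst): 2.74 mM⁻¹ min⁻¹.
- With 0.410 min⁻¹, I committed to 95.6%.
- Midnight doubled the constant in my reckoning, giving 99.4%. For noon I assumed that Wednesday's lag, read as 1.03 min, was erased, which gave 97.1%. I chose midnight, since its figure stood higher than noon's.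
- The forecast said 97%, above mine, with midnight and 98%: “the end of the run is catalyst-controlled”.
- The flask gave 95.4%; midnight gained 4.5 points, and noon gave 97.1%.

    solid substrate ⇌ starting material, rate k1*(cs1 - [starting material]) while solid is left; crystals form when [starting material] > cs1 (solubility = 4.30 mM, k = 0.00796 s⁻¹)
    starting material + free catalyst ⇌ catalyst intermediate A (K = 91.0 M⁻¹, k = 266 M⁻¹ s⁻¹)
    catalyst intermediate B → free catalyst + second product (k = 1.05 s⁻¹)
    second substrate + free catalyst ⇌ catalyst intermediate B (K = 340 M⁻¹, k = 408 M⁻¹ s⁻¹)
    catalyst intermediate A → free catalyst + target (k = 0.636 s⁻¹)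

- From 5.00 min to 10.0 min this flask's own tail gave 2.68 mM⁻¹ min⁻¹ per catalyst, beside my 2.74 mM⁻¹ min⁻¹. The forecast stood; it would have had to be withdrawn had a run shown this flask's target 5 points off, as it moved at 2.4 mol% of free catalyst. Read at 6.0 min, the same flask reckons to 77.2% from Wednesday's remainder, and that neighbouring flask held 76.4%.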